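## Retrosynthetic overview

1. The target is reached from a ten-membered lactone by end-game adjustment at C14 (PMB ether → CHO) and C15 (TBS ether → OH); the ten-membered carbocycle is closed by ring-closing metathesis at C1=C10 on an open-chain α-methylene-γ-lactone.
2. That lactone is made by stitching CO2 between C11 (alkenyl–Bpin) and C6 (allylic methyl carbonate) of an open-chain precursor under Pd/Cu catalysis, forming O–C6 and C11–C12.
3. Enabling feature: C6 is at once the lactone carbinol carbon and the terminus of the C4=C5–C6 allyl unit, and it lies 1,3 to the sp2 carbon C11 of the exocyclic C11=C13 methylene. A C4–C5–C6 π-allyl electrophile and a C11 alkenyl nucleophile therefore bracket CO2 as the five-membered ring O–C6–C7–C11–C12.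
4. The precursor comes from an allenyl carbonate, a β,γ-unsaturated aldehyde and (R)-2-methylbutanoic acid: Pt diboration/allylboration forms C7–C8, relays C7 and C8 from C6 and installs the C11 boron; C6 is set by catalytic asymmetric alkynylation of an enal.
5. Ring order: γ-lactone first (step 13), ten-membered carbocycle second (step 14).

Key step: step 13

Remark: skeletal atoms are named by the germacrane numbers of the target (C12 lactone carbonyl, C13 exocyclic methylene, C14 formyl carbon, C15 hydroxymethyl carbon); compounds 1, 10, 11 and 17 and all un-numbered reagents are taken to be commercial.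

## Route

Step 1
Reactants: 1 4-((tert-butyldimethylsilyl)oxy)but-2-yn-1-ol
Product: 3 (Z)-4-((tert-butyldimethylsilyl)oxy)-3-iodobut-2-en-1-ol, via cyclic sodium alkenylalkoxyaluminate 2 (not isolated)
Conditions: Red-Al, THF, 0 °C → rt; then I2, THF, −78 → 0 °C
Reagents that add atoms: iodine II
Why: Hydroxyl-directed trans-hydroalumination of the propargylic alcohol places aluminium on the distal alkyne carbon inside a five-membered alkoxyaluminate, and iodinolysis with retention should give the (Z)-iodoalkene, which fixes the C4=C5 geometry (C15 trans to C6) carried to the target.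

Step 2
Reactants: 3 (Z)-4-((tert-butyldimethylsilyl)oxy)-3-iodobut-2-en-1-ol
Product: 4 (E)-3-(((tert-butyldimethylsilyl)oxy)methyl)hepta-2,6-dien-1-ol
Conditions: but-3-enylzinc bromide (THF solution), Pd(dppf)Cl2 (5 mol%), THF, rt → 45 °C
Reagents that add atoms: but-3-enylzinc bromide C=CCC[Zn]Br
Why: Negishi sp2–sp3 cross-coupling proceeds with retention of olefin geometry and places the C1–C3 chain cis to C6, the chelating diphosphine suppressing β-hydride elimination.

Step 3
Reactants: 4 (E)-3-(((tert-butyldimethylsilyl)oxy)methyl)hepta-2,6-dien-1-ol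
Product: 5 (E)-3-(((tert-butyldimethylsilyl)oxy)methyl)hepta-2,6-dienal
Conditions: activated MnO2, CH2Cl2, rt
Reagents that add atoms: none
Why: Chemoselective allylic oxidation with MnO2 under neutral conditions should give the β,β-disubstituted enal without E/Z isomerization.

Step 4
Reactants: 5 (E)-3-(((tert-butyldimethylsilyl)oxy)methyl)hepta-2,6-dienal
Product: 6 (3R,4E)-5-(((tert-butyldimethylsilyl)oxy)methyl)-1-(trimethylsilyl)nona-4,8-dien-1-yn-3-ol
Conditions: ethynyltrimethylsilane, Me2Zn, (S,S)-ProPhenol (10 mol%), Ph3P=O (20 mol%), toluene, 4 °C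
Reagents that add atoms: ethynyltrimethylsilane C#C[Si](C)(C)C
Why: Catalytic enantioselective alkynylzinc 1,2-addition to the enal (dinuclear zinc–ProPhenol catalysis) sets the C6 carbinol centre under catalyst control, the ligand enantiomer being the one chosen to deliver the (R)-alcohol.

Step 5
Reactants: 6 (3R,4E)-5-(((tert-butyldimethylsilyl)oxy)methyl)-1-(trimethylsilyl)nona-4,8-dien-1-yn-3-ol
Product: 7 (3R,4E)-5-(((tert-butyldimethylsilyl)oxy)methyl)nona-4,8-dien-1-yn-3-ol
Conditions: K2CO3 (cat.), MeOH, rt
Reagents that add atoms: none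
Why: Base-mediated methanolysis of the C(sp)–Si bond (protodesilylation) leaves the carbinol, the TBS ether and the olefins untouched.

Step 6
Reactants: 7 (3R,4E)-5-(((tert-butyldimethylsilyl)oxy)methyl)nona-4,8-dien-1-yn-3-ol
Product: 8 (4S,5E)-6-(((tert-butyldimethylsilyl)oxy)methyl)deca-1,2,5,9-tetraen-4-ol
Conditions: (CH2O)n, CuI (0.5 equiv), Cy2NH, 1,4-dioxane, reflux
Reagents that add atoms: paraformaldehyde (as formaldehyde) C=O
Why: Crabbé homologation (copper-mediated Mannich alkynylation, then retro-imino-ene hydride transfer) converts the terminal propargylic alcohol into the buta-2,3-dienyl carbinol without touching the stereocentre, whose descriptor changes only through CIP priorities.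

Step 7
Reactants: 8 (4S,5E)-6-(((tert-butyldimethylsilyl)oxy)methyl)deca-1,2,5,9-tetraen-4-ol
Product: 9 (4S,5E)-6-(((tert-butyldimethylsilyl)oxy)methyl)deca-1,2,5,9-tetraen-4-yl methyl carbonate
Conditions: ClCO2Me, pyridine, DMAP (cat.), CH2Cl2, 0 °C
Reagents that add atoms: methyl chloroformate COC(=O)Cl
Why: O-Acylation of the secondary alcohol with the chloroformate installs, with retention at C6, the carbonate that later acts as allylic leaving group and internal methoxide source.

Step 8
Reactants: 10 3-chloro-2-(chloromethyl)prop-1-ene; 11 (4-methoxyphenyl)methanol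
Product: 12 1-(((2-(chloromethyl)allyl)oxy)methyl)-4-methoxybenzene
Conditions: NaH, THF/DMF, 0 °C; then 10 (3 equiv), rt
Reagents that add atoms: none
Why: Williamson etherification with the symmetrical bis-allylic dichloride used in excess should stop at mono-substitution.

Step 9
Reactants: 12 1-(((2-(chloromethyl)allyl)oxy)methyl)-4-methoxybenzene
Product: 13 3-(((4-methoxybenzyl)oxy)methyl)but-3-en-1-ol
Conditions: In powder, NaI (cat.), aq. HCHO (37%), THF/H2O, rt
Reagents that add atoms: formaldehyde C=O
Why: Barbier allylation of formaldehyde by the allylindium formed in situ tolerates water and the PMB ether, and the symmetrical 2-substituted allyl unit leaves no regiochemical question.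

Step 10
Reactants: 13 3-(((4-methoxybenzyl)oxy)methyl)but-3-en-1-ol
Product: 14 3-(((4-methoxybenzyl)oxy)methyl)but-3-enal
Conditions: Dess–Martin periodinane, NaHCO3, CH2Cl2, 0 °C; used crude
Reagents that add atoms: none
Why: Dess–Martin oxidation under bicarbonate buffering should give the β,γ-unsaturated aldehyde without migration of the 1,1-disubstituted olefin into conjugation.

Step 11
Reactants: 9 (4S,5E)-6-(((tert-butyldimethylsilyl)oxy)methyl)deca-1,2,5,9-tetraen-4-yl methyl carbonate; 14 3-(((4-methoxybenzyl)oxy)methyl)but-3-enal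
Product: 16 methyl [(5E,7R,8R,9R)-5-(((tert-butyldimethylsilyl)oxy)methyl)-9-hydroxy-12-((4-methoxybenzyl)oxy)-11-methylidene-8-(1-(pinacolboryl)vinyl)dodeca-1,5-dien-7-yl] carbonate, via (Z)-2-boryl allylboronate 15 (not isolated)
Conditions: B2pin2, Pt(dba)2 (3 mol%), PCy3 (3 mol%), toluene, 50 °C; then 14, toluene, rt → 40 °C; aq. NaHCO3 work-up
Reagents that add atoms: bis(pinacolato)diboron CC1(C)OB(OC1(C)C)B1OC(C)(C)C(C)(C)O1
Why: Platinum-catalysed syn-diboration of the terminal allene C=C bond from the face away from C6 should give the (Z)-2-boryl allylboronate 15, which adds to aldehyde 14 through a chair six-membered transition state (allylboration, C6 substituent axial, hence C7/C8 syn in the crotylation sense), the aldehyde approaching C7 anti to the C6–O bond while H6 eclipses the olefin (allylic 1,3-strain), so that C7 and C8 are both relayed from C6 in one event and the C11 alkenylboronate is left in place.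

Step 12
Reactants: 16 methyl [(5E,7R,8R,9R)-5-(((tert-butyldimethylsilyl)oxy)methyl)-9-hydroxy-12-((4-methoxybenzyl)oxy)-11-methylidene-8-(1-(pinacolboryl)vinyl)dodeca-1,5-dien-7-yl] carbonate; 17 (R)-2-methylbutanoic acid
Product: 18 methyl [(5E,7R,8R,9R)-5-(((tert-butyldimethylsilyl)oxy)methyl)-12-((4-methoxybenzyl)oxy)-11-methylidene-9-(((R)-2-methylbutanoyl)oxy)-8-(1-(pinacolboryl)vinyl)dodeca-1,5-dien-7-yl] carbonate
Conditions: DCC, DMAP (cat.), CH2Cl2, 0 °C → rt
Reagents that add atoms: none
Why: Steglich esterification acylates the only free hydroxyl (C8–OH), and the unactivated α-stereocentre of the acid should not enolize under these conditions.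

Step 13
Reactants: 18 methyl [(5E,7R,8R,9R)-5-(((tert-butyldimethylsilyl)oxy)methyl)-12-((4-methoxybenzyl)oxy)-11-methylidene-9-(((R)-2-methylbutanoyl)oxy)-8-(1-(pinacolboryl)vinyl)dodeca-1,5-dien-7-yl] carbonate
Product: 19 (4R,5R)-5-[(E)-2-(((tert-butyldimethylsilyl)oxy)methyl)hexa-1,5-dien-1-yl]-4-[(1R)-3-(((4-methoxybenzyl)oxy)methyl)-1-(((R)-2-methylbutanoyl)oxy)but-3-en-1-yl]-3-methylidenedihydrofuran-2(3H)-one
Conditions: CO2 (1 atm), Pd2(dba)3 (2.5 mol%), dppf (6 mol%), (IPr)CuCl (10 mol%), NaOt-Bu (10 mol%), THF, 50 °C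
Reagents that add atoms: carbon dioxide O=C=O
Why: Proposed new method: Pd(0)/dppf ionizes the C6 allylic methyl carbonate of 18 anti to the leaving group to the cationic C4–C5–C6 π-allyl complex, and the expelled methyl carbonate (in equilibrium with methoxide and CO2) turns the copper into (IPr)Cu–OMe, which takes the C11 alkenyl group from boron; the alkenylcopper inserts CO2 (C11–C12 bond) and the resulting carboxylate attacks C6 of the π-allyl anti to palladium (O–C6 bond), so that boron, methoxide and CO2 are exchanged in a base-free cycle. The closest known reaction types are the NHC–copper-catalysed carboxylation of alkenylboronic esters with CO2 (alkoxide-promoted boron-to-copper transmetalation), the Tsuji–Trost allylic substitution with carboxylate nucleophiles, and cooperative Cu/Pd catalysis in which an allylic carbonate is both electrophile and alkoxide source. The γ-lactone ring (O–C6–C7–C11–C12) closes by 5-exo attack of the carboxylate oxygen on the C6 terminus, whereas attack at C4 would give a seven-membered ring and a fully substituted C–O centre and is disfavoured. C6 is re-formed with overall retention (double inversion), so the trans ring fusion (H6 anti to H7) is dictated by the C6/C7 configuration of 18, and the C4=C5 geometry is kept because C6 ionizes with H6 in the allyl plane (allylic strain with C3) and the C4 terminus is never σ-bound. The step needs CO2 insertion to outrun both C–C coupling of the alkenyl group with the allyl unit and capture of the allyl by methoxide: the chelating diphosphine leaves no site on palladium for transmetalation, the CO2 atmosphere keeps methoxide masked as methyl carbonate and feeds the copper, and C–C coupling would have to form a three-membered ring (at C6) or a congested five-membered ring (at C4).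

Step 14
Reactants: 19 (4R,5R)-5-[(E)-2-(((tert-butyldimethylsilyl)oxy)methyl)hexa-1,5-dien-1-yl]-4-[(1R)-3-(((4-methoxybenzyl)oxy)methyl)-1-(((R)-2-methylbutanoyl)oxy)but-3-en-1-yl]-3-methylidenedihydrofuran-2(3H)-one
Product: 20 (1(10)E,4E,6R,7R,8R)-15-((tert-butyldimethylsilyl)oxy)-14-((4-methoxybenzyl)oxy)-8-(((R)-2-methylbutanoyl)oxy)germacra-1(10),4,11(13)-trien-12,6-olide
Conditions: Grubbs second-generation catalyst (10 mol%), toluene (1 mM), 80 °C
Reagents that add atoms: none
Why: Ring-closing olefin metathesis between the monosubstituted C1 vinyl group and the 1,1-disubstituted C10 olefin, pre-organized by the trans-lactone, should give the ten-membered ring with the ring-cis C1=C10 geometry that the medium ring imposes (CIP descriptor E), the electron-poor C11=C13 methylene and the trisubstituted C4=C5 olefin being poor metathesis partners.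

Step 15
Reactants: 20 (1(10)E,4E,6R,7R,8R)-15-((tert-butyldimethylsilyl)oxy)-14-((4-methoxybenzyl)oxy)-8-(((R)-2-methylbutanoyl)oxy)germacra-1(10),4,11(13)-trien-12,6-olide
Product: 21 (1(10)E,4E,6R,7R,8R)-15-((tert-butyldimethylsilyl)oxy)-14-hydroxy-8-(((R)-2-methylbutanoyl)oxy)germacra-1(10),4,11(13)-trien-12,6-olide
Conditions: DDQ, CH2Cl2/pH 7 buffer, 0 °C
Reagents that add atoms: none
Why: Oxidative cleavage of the p-methoxybenzyl ether by DDQ (benzylic oxidation to the oxocarbenium ion, then hydrolysis) spares the silyl ether, the esters and the conjugated lactone.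

Step 16
Reactants: 21 (1(10)E,4E,6R,7R,8R)-15-((tert-butyldimethylsilyl)oxy)-14-hydroxy-8-(((R)-2-methylbutanoyl)oxy)germacra-1(10),4,11(13)-trien-12,6-olide
Product: 22 (1(10)E,4E,6R,7R,8R)-15-((tert-butyldimethylsilyl)oxy)-8-(((R)-2-methylbutanoyl)oxy)-14-oxogermacra-1(10),4,11(13)-trien-12,6-olide
Conditions: activated MnO2, CH2Cl2, rt
Reagents that add atoms: none
Why: MnO2 oxidizes the primary allylic alcohol to the conjugated enal chemoselectively and without olefin isomerization.

Step 17
Reactants: 22 (1(10)E,4E,6R,7R,8R)-15-((tert-butyldimethylsilyl)oxy)-8-(((R)-2-methylbutanoyl)oxy)-14-oxogermacra-1(10),4,11(13)-trien-12,6-olide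
Product: 23 (1(10)E,4E,6R,7R,8R)-15-hydroxy-8-(((R)-2-methylbutanoyl)oxy)-14-oxogermacra-1(10),4,11(13)-trien-12,6-olide (CNP0168859.5)
Conditions: HF·pyridine, pyridine, THF, 0 °C → rt
Reagents that add atoms: none
Why: Buffered fluoride-mediated desilylation cleaves the primary TBS ether without conjugate addition to the α-methylene lactone or the enal.

## Compound list

1 | 4-((tert-butyldimethylsilyl)oxy)but-2-yn-1-ol | OCC#CCO[Si](C)(C)C(C)(C)C | starting material
2 | cyclic sodium alkenylalkoxyaluminate from trans-hydroalumination of 1 | [Na+].COCCO[Al-]1(OCCOC)OCC=C1CO[Si](C)(C)C(C)(C)C | intermediate (not isolated)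
3 | (Z)-4-((tert-butyldimethylsilyl)oxy)-3-iodobut-2-en-1-ol | OC/C=C(\I)CO[Si](C)(C)C(C)(C)C | intermediate
4 | (E)-3-(((tert-butyldimethylsilyl)oxy)methyl)hepta-2,6-dien-1-ol | OC/C=C(\CCC=C)CO[Si](C)(C)C(C)(C)C | intermediate
5 | (E)-3-(((tert-butyldimethylsilyl)oxy)methyl)hepta-2,6-dienal | O=C/C=C(\CCC=C)CO[Si](C)(C)C(C)(C)C | intermediate
6 | (3R,4E)-5-(((tert-butyldimethylsilyl)oxy)methyl)-1-(trimethylsilyl)nona-4,8-dien-1-yn-3-ol | O[C@H](/C=C(/CO[Si](C)(C)C(C)(C)C)CCC=C)C#C[Si](C)(C)C | intermediate
7 | (3R,4E)-5-(((tert-butyldimethylsilyl)oxy)methyl)nona-4,8-dien-1-yn-3-ol | O[C@H](/C=C(/CO[Si](C)(C)C(C)(C)C)CCC=C)C#C | intermediate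
8 | (4S,5E)-6-(((tert-butyldimethylsilyl)oxy)methyl)deca-1,2,5,9-tetraen-4-ol | O[C@H](/C=C(/CO[Si](C)(C)C(C)(C)C)CCC=C)C=C=C | intermediate
9 | (4S,5E)-6-(((tert-butyldimethylsilyl)oxy)methyl)deca-1,2,5,9-tetraen-4-yl methyl carbonate | COC(=O)O[C@H](/C=C(/CO[Si](C)(C)C(C)(C)C)CCC=C)C=C=C | intermediate
10 | 3-chloro-2-(chloromethyl)prop-1-ene | C=C(CCl)CCl | starting material
11 | (4-methoxyphenyl)methanol | COc1ccc(CO)cc1 | starting material
12 | 1-(((2-(chloromethyl)allyl)oxy)methyl)-4-methoxybenzene | C=C(CCl)COCc1ccc(OC)cc1 | intermediate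
13 | 3-(((4-methoxybenzyl)oxy)methyl)but-3-en-1-ol | OCCC(=C)COCc1ccc(OC)cc1 | intermediate
14 | 3-(((4-methoxybenzyl)oxy)methyl)but-3-enal | O=CCC(=C)COCc1ccc(OC)cc1 | intermediate
15 | methyl (2Z,4S,5E)-6-(((tert-butyldimethylsilyl)oxy)methyl)-1,2-bis(4,4,5,5-tetramethyl-1,3,2-dioxaborolan-2-yl)deca-2,5,9-trien-4-yl carbonate | COC(=O)O[C@H](/C=C(/CO[Si](C)(C)C(C)(C)C)CCC=C)/C=C(B1OC(C)(C)C(C)(C)O1)\CB1OC(C)(C)C(C)(C)O1 | intermediate (not isolated)
16 | methyl [(5E,7R,8R,9R)-5-(((tert-butyldimethylsilyl)oxy)methyl)-9-hydroxy-12-((4-methoxybenzyl)oxy)-11-methylidene-8-(1-(pinacolboryl)vinyl)dodeca-1,5-dien-7-yl] carbonate (germacrane numbers: 6R,7R,8R; C6 carbonate, C8 OH, C11 Bpin) | C=C(B1OC(C)(C)C(C)(C)O1)[C@@H]([C@H](OC(=O)OC)/C=C(/CO[Si](C)(C)C(C)(C)C)CCC=C)[C@H](O)CC(=C)COCc2ccc(OC)cc2 | intermediate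
17 | (R)-2-methylbutanoic acid | CC[C@@H](C)C(=O)O | starting material
18 | methyl [(5E,7R,8R,9R)-5-(((tert-butyldimethylsilyl)oxy)methyl)-12-((4-methoxybenzyl)oxy)-11-methylidene-9-(((R)-2-methylbutanoyl)oxy)-8-(1-(pinacolboryl)vinyl)dodeca-1,5-dien-7-yl] carbonate | C=C(B1OC(C)(C)C(C)(C)O1)[C@@H]([C@H](OC(=O)OC)/C=C(/CO[Si](C)(C)C(C)(C)C)CCC=C)[C@H](OC(=O)[C@H](C)CC)CC(=C)COCc2ccc(OC)cc2 | intermediate
19 | (4R,5R)-5-[(E)-2-(((tert-butyldimethylsilyl)oxy)methyl)hexa-1,5-dien-1-yl]-4-[(1R)-3-(((4-methoxybenzyl)oxy)methyl)-1-(((R)-2-methylbutanoyl)oxy)but-3-en-1-yl]-3-methylidenedihydrofuran-2(3H)-one | C=C1C(=O)O[C@H](/C=C(/CO[Si](C)(C)C(C)(C)C)CCC=C)[C@H]1[C@H](OC(=O)[C@H](C)CC)CC(=C)COCc2ccc(OC)cc2 | intermediate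
20 | (1(10)E,4E,6R,7R,8R)-15-((tert-butyldimethylsilyl)oxy)-14-((4-methoxybenzyl)oxy)-8-(((R)-2-methylbutanoyl)oxy)germacra-1(10),4,11(13)-trien-12,6-olide | C=C1C(=O)O[C@@H]2/C=C(/CO[Si](C)(C)C(C)(C)C)CC/C=C(/COCc3ccc(OC)cc3)C[C@@H](OC(=O)[C@H](C)CC)[C@@H]12 | intermediate
21 | (1(10)E,4E,6R,7R,8R)-15-((tert-butyldimethylsilyl)oxy)-14-hydroxy-8-(((R)-2-methylbutanoyl)oxy)germacra-1(10),4,11(13)-trien-12,6-olide | C=C1C(=O)O[C@@H]2/C=C(/CO[Si](C)(C)C(C)(C)C)CC/C=C(/CO)C[C@@H](OC(=O)[C@H](C)CC)[C@@H]12 | intermediate
22 | (1(10)E,4E,6R,7R,8R)-15-((tert-butyldimethylsilyl)oxy)-8-(((R)-2-methylbutanoyl)oxy)-14-oxogermacra-1(10),4,11(13)-trien-12,6-olide | C=C1C(=O)O[C@@H]2/C=C(/CO[Si](C)(C)C(C)(C)C)CC/C=C(/C=O)C[C@@H](OC(=O)[C@H](C)CC)[C@@H]12 | intermediate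
23 | (1(10)E,4E,6R,7R,8R)-15-hydroxy-8-(((R)-2-methylbutanoyl)oxy)-14-oxogermacra-1(10),4,11(13)-trien-12,6-olide (CNP0168859.5) | C=C1C(=O)O[C@@H]2/C=C(/CO)CC/C=C(/C=O)C[C@@H](OC(=O)[C@H](C)CC)[C@@H]12 | target

## Step count and risks

Total: 17 steps. Longest linear sequence: 14 steps (steps 1–7 and 11–17).

Steps most likely to fail:

1. Step 13 (Proposed new method). The π-allyl intermediate may be intercepted before the carboxylate exists, by O-allylation with methoxide or by C–C coupling of the alkenyl metal with the allyl unit. Boron-to-copper transfer at the hindered 1,1-disubstituted alkenylboronate may be slow, with protodeboronation competing. Exchange of the π-allyl face by Pd(0) would erode the trans ring fusion. The fallback uses known chemistry, sets out from 18 and comes back at 19. The two bonds are made in two separate operations: the alkenylboronate of 18 is first carboxylated on its own by NHC–copper catalysis [(IPr)CuCl, CsF, CO2 (1 atm), THF, 60 °C; mildly acidic work-up] to the 2-substituted acrylic acid F1. The acid is then closed onto the allylic carbonate by a conventional palladium-catalysed allylic substitution [Pd(PPh3)4, THF, rt], the methoxide released from the carbonate deprotonating the acid, to give 19.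

2. Step 11. Pt(0) may ionize the doubly allylic carbonate of 9 or 15 before or after diboration, and the (Z)-geometry of the allylboronate or the facial bias from C6 may erode, giving C7/C8 diastereomers. The fallback sets out from 8 and comes back at 18; it carries C6 as a robust, bulkier silyl ether and installs the leaving group only after the union. Allenol 8 would be silylated (TESCl, imidazole, CH2Cl2) to the triethylsilyl ether F2. Diboration/allylboration with 14 under the conditions of step 11 would give the hydroxy alkenylboronate F3. Steglich esterification with 17 would give the ester F4. Selective removal of the triethylsilyl group (PPTS, MeOH, 0 °C) would give the allylic alcohol F5. Methyl chloroformate/pyridine would then give 18.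

3. Step 14. Closure to a trisubstituted olefin in a ten-membered ring may be slow, with competing oligomerization or formation of the ring-trans isomer. The fallback sets out from 18 and comes back at 20; it reverses the order of ring formation. Metathesis would be run on the open-chain carbonate 18 (same ruthenium catalyst, high dilution) to give the ten-membered allylic carbonate F6. The CO2 lactonization of step 13, or its two-stage variant, would then be run on F6 and give 20 directly, the macrocycle holding C11 and C6 close together.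

Further compounds
F1 | step 13 | open-chain 2-substituted acrylic acid, C11–CO2H in place of C11–Bpin of 18 (same configuration) | C=C(C(=O)O)[C@@H]([C@H](OC(=O)OC)/C=C(/CO[Si](C)(C)C(C)(C)C)CCC=C)[C@H](OC(=O)[C@H](C)CC)CC(=C)COCc2ccc(OC)cc2
F2 | step 11 | (4S,5E)-6-(((tert-butyldimethylsilyl)oxy)methyl)-4-((triethylsilyl)oxy)deca-1,2,5,9-tetraene | CC[Si](CC)(CC)O[C@H](/C=C(/CO[Si](C)(C)C(C)(C)C)CCC=C)C=C=C
F3 | step 11 | C6 triethylsilyl ether analogue of 16 (C8–OH free, C11–Bpin; same configuration) | C=C(B1OC(C)(C)C(C)(C)O1)[C@@H]([C@H](O[Si](CC)(CC)CC)/C=C(/CO[Si](C)(C)C(C)(C)C)CCC=C)[C@H](O)CC(=C)COCc2ccc(OC)cc2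
F4 | step 11 | C6 triethylsilyl ether analogue of 18 (C8 (R)-2-methylbutanoate; same configuration) | C=C(B1OC(C)(C)C(C)(C)O1)[C@@H]([C@H](O[Si](CC)(CC)CC)/C=C(/CO[Si](C)(C)C(C)(C)C)CCC=C)[C@H](OC(=O)[C@H](C)CC)CC(=C)COCc2ccc(OC)cc2
F5 | step 11 | C6 hydroxy analogue of 18 (free allylic alcohol; same configuration) | C=C(B1OC(C)(C)C(C)(C)O1)[C@@H]([C@H](O)/C=C(/CO[Si](C)(C)C(C)(C)C)CCC=C)[C@H](OC(=O)[C@H](C)CC)CC(=C)COCc2ccc(OC)cc2
F6 | step 14 | ten-membered allylic methyl carbonate carrying the C11 alkenyl–Bpin (ring-closed 18; same configuration; ring-cis C1=C10 and C4=C5) | C=C(B1OC(C)(C)C(C)(C)O1)[C@H]2[C@H](OC(=O)OC)/C=C(/CO[Si](C)(C)C(C)(C)C)CC/C=C(/COCc3ccc(OC)cc3)C[C@H]2OC(=O)[C@H](C)CC
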